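**Assumption:** the target (5,7,3',4'-tetrahydroxy-2',5'-diprenylisoflavone) has no stereocentre and no stereogenic double bond. It is achiral, so there is no enantiomer to control and the route needs no stereochemical step.

## Retrosynthetic overview

1. I avoid the usual plan, a Suzuki coupling of a 3-iodochromone with a pre-prenylated B-ring boronate. Both prenyl C–C bonds are instead made at once, last, on the finished isoflavone.
2. Key step: a double aromatic Claisen rearrangement of the 3',4'-bis(1,1-dimethylallyl) catechol ether. 4'-O migrates to C5' and 3'-O migrates to C2', and allyl inversion gives the prenyl groups directly.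
3. The bis-ether comes from 7-O-TIPS-orobol by a Pd(0)-catalysed double O-reverse-prenylation. The chelated 5-OH needs no protecting group.
4. Orobol comes from phloroglucinol, 3,4-dihydroxyphenylacetic acid and one carbon from DMF, in one pot.
5. Ring order: rings A and B are purchased. The pyranone ring C is the only ring formed (step 1).

## Route

**Step 1**
Reactants: 1 phloroglucinol; 2 3,4-dihydroxyphenylacetic acid
Product: 4 orobol (5,7,3',4'-tetrahydroxyisoflavone), via deoxybenzoin 3 (not isolated)
Conditions: BF3·OEt2 (as solvent), 85 °C, 1.5 h; then DMF, MsCl, 50→90 °C, 2 h; aq. NaOAc, then H2O work-up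
Reagents that add atoms: N,N-dimethylformamide CN(C)C=O
Why: Friedel–Crafts (Houben–Hoesch-type) acylation of phloroglucinol gives the deoxybenzoin, whose active CH2 is formylated Vilsmeier-style by the DMF/MsCl iminium salt and closes onto the ortho-OH with loss of Me2NH, while the acidic BF3 medium keeps the free phenols inert.

**Step 2**
Reactants: 4 orobol
Product: 5 7-O-triisopropylsilyl-orobol
Conditions: TIPSCl (1.05 equiv), imidazole (1.1 equiv), DMF, 0 °C, Ar
Reagents that add atoms: triisopropylsilyl chloride CC(C)[Si](Cl)(C(C)C)C(C)C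
Why: In this chemoselective silylation the 7-OH (vinylogous acid, pKa about 7) is more than 2 pKa units more acidic and less hindered than the catechol OH groups, and the 5-OH is locked in a hydrogen bond to C4=O, so one equivalent of a bulky silyl chloride goes to O-7.

**Step 3**
Reactants: 6 2-methylbut-3-en-2-ol
Product: 8 tert-butyl 2-methylbut-3-en-2-yl carbonate, via lithium alkoxide 7 (not isolated)
Conditions: n-BuLi (1.0 equiv), THF, −78→0 °C; Boc2O (1.0 equiv), 0 °C→rt; H2O quench
Reagents that add atoms: di-tert-butyl dicarbonate CC(C)(C)OC(=O)OC(=O)OC(C)(C)C; n-butyllithium [Li]CCCC (supplies only the Li of 7)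
Why: O-acylation of a tertiary lithium alkoxide with Boc2O gives the mixed carbonate, and the expelled tert-butyl carbonate ion collapses to CO2 and tert-butoxide.

**Step 4**
Reactants: 5 7-O-triisopropylsilyl-orobol; 8 tert-butyl 2-methylbut-3-en-2-yl carbonate (2.5 equiv)
Product: 10 7-O-TIPS-3',4'-bis-O-(1,1-dimethylallyl)orobol, via 4'-mono-ether 9 (not isolated)
Conditions: Pd(PPh3)4 (10 mol %), THF, 0–5 °C, Ar, stopped as soon as 9 is consumed
Reagents that add atoms: none
Why: In this Tsuji–Trost decarboxylative O-allylation the tert-butoxide released on ionisation deprotonates only the catechol OH groups, and at low temperature the phenoxide attacks the dimethyl-substituted π-allyl terminus to give the kinetic tertiary (reverse-prenyl) ethers, under near-neutral conditions that spare the TIPS ether and the chelated 5-OH.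

**Step 5 (key step)**
Reactants: 10 7-O-TIPS-3',4'-bis-O-(1,1-dimethylallyl)orobol
Product: 12 7-O-TIPS-5,3',4'-trihydroxy-2',5'-diprenylisoflavone, via mono-Claisen phenol 11 (not isolated)
Conditions: degassed PhMe (0.02 M), BHT (cat.), sealed tube, 110 °C, Ar, 12 h
Reagents that add atoms: none
Why: In this double aromatic Claisen rearrangement each O–CMe2–CH=CH2 unit shifts [3,3] with allyl inversion to its only H-bearing ortho carbon (4'-O→C5', then 3'-O→C2'), and irreversible tautomerisation to the phenol drains the reversible ipso shifts, so the non-fused B ring, which lacks bond fixation and would give an unactivated dienone, should not divert into a Claisen/Diels–Alder cage; no stereocentre is formed.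

**Step 6**
Reactants: 12 7-O-TIPS-5,3',4'-trihydroxy-2',5'-diprenylisoflavone
Product: 13 5,7,3',4'-tetrahydroxy-2',5'-diprenylisoflavone (target, CNP0231389.0)
Conditions: TBAF (1.1 equiv), AcOH (1.2 equiv), THF, 0 °C, 15 min, Ar
Reagents that add atoms: none
Why: Buffered fluoride desilylation cleaves the activated aryl silyl ether within minutes and avoids both the acid that would cyclise an ortho-prenylphenol to a chroman and the strong base that would open the pyranone or promote oxidation of the catechol.

## Compound list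

1 | phloroglucinol | Oc1cc(O)cc(O)c1 | starting material
2 | 3,4-dihydroxyphenylacetic acid | OC(=O)Cc1ccc(O)c(O)c1 | starting material
3 | 2-(3,4-dihydroxyphenyl)-1-(2,4,6-trihydroxyphenyl)ethanone (deoxybenzoin) | O=C(Cc1ccc(O)c(O)c1)c1c(O)cc(O)cc1O | intermediate (not isolated)
4 | orobol (5,7,3',4'-tetrahydroxyisoflavone) | O=c1c(-c2ccc(O)c(O)c2)coc2cc(O)cc(O)c12 | intermediate
5 | 7-O-triisopropylsilyl-orobol | CC(C)[Si](Oc1cc(O)c2c(c1)occ(-c1ccc(O)c(O)c1)c2=O)(C(C)C)C(C)C | intermediate
6 | 2-methylbut-3-en-2-ol | CC(C)(O)C=C | starting material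
7 | lithium 2-methylbut-3-en-2-olate | [Li+].[O-]C(C)(C)C=C | intermediate (not isolated)
8 | tert-butyl 2-methylbut-3-en-2-yl carbonate | CC(C)(C)OC(=O)OC(C)(C)C=C | intermediate
9 | 7-O-TIPS-4'-O-(1,1-dimethylallyl)orobol | CC(C)[Si](Oc1cc(O)c2c(c1)occ(-c1ccc(OC(C)(C)C=C)c(O)c1)c2=O)(C(C)C)C(C)C | intermediate (not isolated)
10 | 7-O-TIPS-3',4'-bis-O-(1,1-dimethylallyl)orobol | CC(C)[Si](Oc1cc(O)c2c(c1)occ(-c1ccc(OC(C)(C)C=C)c(OC(C)(C)C=C)c1)c2=O)(C(C)C)C(C)C | intermediate
11 | 7-O-TIPS-5,4'-dihydroxy-3'-O-(1,1-dimethylallyl)-5'-prenylisoflavone | CC(C)[Si](Oc1cc(O)c2c(c1)occ(-c1cc(CC=C(C)C)c(O)c(OC(C)(C)C=C)c1)c2=O)(C(C)C)C(C)C | intermediate (not isolated)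
12 | 7-O-TIPS-5,3',4'-trihydroxy-2',5'-diprenylisoflavone | CC(C)[Si](Oc1cc(O)c2c(c1)occ(-c1cc(CC=C(C)C)c(O)c(O)c1CC=C(C)C)c2=O)(C(C)C)C(C)C | intermediate
13 | 5,7,3',4'-tetrahydroxy-2',5'-diprenylisoflavone | CC(C)=CCc1cc(-c2coc3cc(O)cc(O)c3c2=O)c(CC=C(C)C)c(O)c1O | target

## Step count and risk

Total steps: 6. Longest linear sequence: 5 (steps 1, 2, 4, 5, 6). Step 3 is a one-step side branch.

**Most likely to fail, first: step 5 (double Claisen).** The risks are attack at the crowded C2', ionisation of the tertiary ethers back to the phenol, and trapping of an ipso-shifted dienone by Diels–Alder reaction.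

The fallback sets out from 5 and replaces the reverse-prenyl unit by plain allyl, building the trisubstituted alkenes afterwards:
- Compound 5 is O-allylated under neutral conditions (allyl methyl carbonate, Pd(PPh3)4, THF) to 7-O-TIPS-3',4'-bis-O-allylorobol F1.
- F1 is heated in N,N-diethylaniline at 190 °C. This is the well-behaved diallyl-catechol Claisen, and it gives 7-O-TIPS-2',5'-diallyl-5,3',4'-trihydroxyisoflavone F2.
- A double olefin cross-metathesis of F2 with 2-methyl-2-butene (Grubbs II, CH2Cl2, 40 °C) comes back to the route at 12.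

**Second: step 4 (double tertiary etherification of a catechol).** The risks are stalling at the mono-ether 9 and Pd-mediated isomerisation to the linear prenyl ethers.

The fallback sets out from 5 and makes the C–O bonds through a copper acetylide/allenylidene pathway instead of a π-allyl complex:
- 3-Chloro-3-methylbut-1-yne, CuCl2 (cat.) and DBU in MeCN at 0 °C give 7-O-TIPS-3',4'-bis-O-(1,1-dimethylpropargyl)orobol F3.
- Lindlar semi-hydrogenation of F3 (H2, Pd/CaCO3–Pb, quinoline, EtOAc) comes back to the route at 10.

**Third: step 2 (site-selective mono-silylation of a tetraphenol).** The risk is competing silylation at the catechol.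

The fallback sets out from 4 and masks the catechol explicitly:
- Dichlorodiphenylmethane in diphenyl ether at 175 °C gives orobol 3',4'-O-diphenylmethylene ketal F4.
- TIPSCl and imidazole then have only the 7-OH available and give 7-O-TIPS-orobol 3',4'-O-diphenylmethylene ketal F5.
- Brief hydrogenolysis of F5 (H2, Pd/C, THF/EtOH) releases the catechol and comes back to the route at 5.

## Further compounds

F1 | step 5 | 7-O-TIPS-3',4'-bis-O-allylorobol | CC(C)[Si](Oc1cc(O)c2c(c1)occ(-c1ccc(OCC=C)c(OCC=C)c1)c2=O)(C(C)C)C(C)C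
F2 | step 5 | 7-O-TIPS-2',5'-diallyl-5,3',4'-trihydroxyisoflavone | CC(C)[Si](Oc1cc(O)c2c(c1)occ(-c1cc(CC=C)c(O)c(O)c1CC=C)c2=O)(C(C)C)C(C)C
F3 | step 4 | 7-O-TIPS-3',4'-bis-O-(1,1-dimethylpropargyl)orobol | CC(C)[Si](Oc1cc(O)c2c(c1)occ(-c1ccc(OC(C)(C)C#C)c(OC(C)(C)C#C)c1)c2=O)(C(C)C)C(C)C
F4 | step 2 | orobol 3',4'-O-diphenylmethylene ketal | O=c1c(-c2ccc3c(c2)OC(c2ccccc2)(c2ccccc2)O3)coc2cc(O)cc(O)c12
F5 | step 2 | 7-O-TIPS-orobol 3',4'-O-diphenylmethylene ketal | CC(C)[Si](Oc1cc(O)c2c(c1)occ(-c1ccc3c(c1)OC(c1ccccc1)(c1ccccc1)O3)c2=O)(C(C)C)C(C)C
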